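**Retrosynthetic overview**

1. The C8–O ester bond is made last but one, from a C8–B bond: boron is the stereodefined placeholder for the C8 oxygen and is turned directly into the side-chain ester with retention (new C–O step).
2. The α-methylene-γ-lactone comes from C6–O bond formation (thermodynamic ketone reduction, then lactonisation onto a C7 acetate arm) followed by α-methylenation.
3. The C5 and C7 branches come from two α-functionalisations of the C6 ketone: alkylation at C7 and Pd α-alkenylation at C5 with kinetic protonation.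
4. C8–B comes from a catalyst-controlled Cu conjugate borylation; the quaternary C10 comes from a Cu-catalysed asymmetric conjugate vinylation of 3-methylcyclohex-2-enone.
5. Ring order: the carbocycle is the starting enone; the lactone ring is closed in step 7.

Assumption: C1–C15 are elemane locants of the target (β = face of the C10 methyl; pin = pinacolato; TBDPS = tert-butyldiphenylsilyl), and the ligand enantiomers in steps 2 and 4 are the ones that give the drawn configurations.

**Route**

Step 1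
Reactants: 1 2-bromoprop-2-en-1-ol
Product: 2 (2-bromoallyloxy)(tert-butyl)diphenylsilane
Conditions: TBDPSCl, imidazole, CH2Cl2, 0 °C → rt
Reagents that add atoms: tert-butyl(chloro)diphenylsilane, CC(C)(C)[Si](Cl)(c1ccccc1)c1ccccc1
Why: Standard silyl ether formation protects the future C15 hydroxyl; no stereocentre is involved.

Step 2
Reactants: 3 3-methylcyclohex-2-en-1-one
Product: 4 (R)-3-methyl-3-vinylcyclohexan-1-one
Conditions: CH2=CHAlMe2, CuTC (5 mol %), chiral phosphinamine ligand (10 mol %), Et2O, −30 °C; aq NH4Cl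
Reagents that add atoms: dimethyl(vinyl)aluminium, C=C[Al](C)C
Why: Copper-catalysed asymmetric conjugate addition of an alkenylalane to a β-substituted enone builds the quaternary C10, its (R) configuration being set by the ligand.

Step 3
Reactants: 4 (R)-3-methyl-3-vinylcyclohexan-1-one
Product: 5 (R)-5-methyl-5-vinylcyclohex-2-en-1-one
Conditions: IBX, DMSO, 70 °C
Reagents that add atoms: none
Why: IBX dehydrogenation of the ketone can only desaturate C7–C8 because the other α-carbon is flanked by the quaternary C10, so a single enone forms.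

Step 4
Reactants: 5 (R)-5-methyl-5-vinylcyclohex-2-en-1-one
Product: 6 (3R,5S)-3-methyl-5-(4,4,5,5-tetramethyl-1,3,2-dioxaborolan-2-yl)-3-vinylcyclohexan-1-one
Conditions: B2pin2, CuCl (3 mol %), Josiphos-type ligand (3 mol %), NaOt-Bu (5 mol %), MeOH, THF, rt
Reagents that add atoms: bis(pinacolato)diboron, CC1(C)OB(OC1(C)C)B1OC(C)(C)C(C)(C)O1
Why: Copper-catalysed asymmetric conjugate borylation sets C8 under ligand control (methyl and vinyl at C10 give no substrate bias), placing boron cis to the vinyl group so that both sit equatorial and the C10 methyl is axial.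

Step 5
Reactants: 6 (3R,5S)-3-methyl-5-(4,4,5,5-tetramethyl-1,3,2-dioxaborolan-2-yl)-3-vinylcyclohexan-1-one
Product: 8 ethyl 2-[4-methyl-2-oxo-6-(pinacolboryl)-4-vinylcyclohexyl]acetate (7β-CH2CO2Et; 8α-B), via lithium enolate 7 (not isolated)
Conditions: LDA, THF, −78 °C; ICH2CO2Et, DMPU, −78 → −40 °C
Reagents that add atoms: ethyl iodoacetate, CCOC(=O)CI
Why: Kinetic enolate alkylation occurs at the C7 methylene (the C5 methylene is neopentylic) and anti to the C8 boryl group, giving the trans-diequatorial 7β,8α product; a boryl group cannot be lost by E1cB as a protected oxygen could.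

Step 6
Reactants: 8 ethyl 2-[4-methyl-2-oxo-6-(pinacolboryl)-4-vinylcyclohexyl]acetate; 2 (2-bromoallyloxy)(tert-butyl)diphenylsilane
Product: 11 ethyl 2-[3-[3-(tert-butyldiphenylsilyloxy)prop-1-en-2-yl]-4-methyl-2-oxo-6-(pinacolboryl)-4-vinylcyclohexyl]acetate (5β; 7β; 8α-B), via lithium enolate 9 (not isolated), via lithium dienolate 10 (not isolated)
Conditions: Pd2(dba)3 (2.5 mol %), t-Bu3P·HBF4 (6 mol %), LiHMDS (2.3 equiv), PhMe, rt; then AcOH, THF, −78 °C
Reagents that add atoms: none
Why: Palladium-catalysed ketone α-alkenylation (Buchwald-type enolate vinylation) takes place at the only α-methylene, C5; the more acidic product remains as its dienolate and is protonated kinetically at C5 from the α face, anti to the axial C10 methyl (deconjugative protonation as in pulegone → isopulegone), which leaves the alkenyl group 5β.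

Step 7
Reactants: 11 ethyl 2-[3-[3-(tert-butyldiphenylsilyloxy)prop-1-en-2-yl]-4-methyl-2-oxo-6-(pinacolboryl)-4-vinylcyclohexyl]acetate
Product: 13 8α-(pinacolboryl)-15-(tert-butyldiphenylsilyloxy)elema-1,3-dien-12,6α-olide, via hydroxy ester 12 (not isolated)
Conditions: SmI2, H2O, THF, 0 °C; then PPTS (cat.), PhMe, 60 °C
Reagents that add atoms: none
Why: Single-electron reduction with samarium diiodide gives the thermodynamically favoured equatorial 6α-alcohol (an axial OH would be 1,3-diaxial to the C10 methyl), and acid-catalysed lactonisation then forms the C6–O bond of the trans-fused γ-lactone.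

Step 8
Reactants: 13 8α-(pinacolboryl)-15-(tert-butyldiphenylsilyloxy)elema-1,3-dien-12,6α-olide
Product: 17 8α-(pinacolboryl)-15-(tert-butyldiphenylsilyloxy)elema-1,3,11(13)-trien-12,6α-olide, via lithium enolate 14 (not isolated), via Mannich base 15 (not isolated), via ammonium iodide 16 (not isolated)
Conditions: LDA, THF, −78 °C; CH2=NMe2+ I−, −78 °C → rt; MeI, MeOH; aq NaHCO3
Reagents that add atoms: Eschenmoser's salt, C=[N+](C)C.[I-]
Why: Mannich reaction of the lactone enolate with Eschenmoser's salt, N-methylation and Hofmann-type elimination install the exocyclic methylene without touching any stereocentre or the C–B bond.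

Step 9
Reactants: 18 methyl (R)-3-hydroxy-2-methylpropanoate
Product: 19 methyl (R)-3-(tert-butyldiphenylsilyloxy)-2-methylpropanoate
Conditions: TBDPSCl, imidazole, CH2Cl2, rt
Reagents that add atoms: tert-butyl(chloro)diphenylsilane, CC(C)(C)[Si](Cl)(c1ccccc1)c1ccccc1
Why: Silyl ether formation on the Roche ester; the stereocentre is carried over from the chiral pool.

Step 10
Reactants: 19 methyl (R)-3-(tert-butyldiphenylsilyloxy)-2-methylpropanoate
Product: 20 (R)-3-(tert-butyldiphenylsilyloxy)-2-methylpropanoic acid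
Conditions: LiOH, THF/H2O, 0 °C; then 1 M HCl
Reagents that add atoms: lithium hydroxide, [Li+].[OH-]
Why: Cold saponification of the methyl ester is a standard operation on this Roche-ester derivative and leaves the α-stereocentre intact.

Step 11
Reactants: 20 (R)-3-(tert-butyldiphenylsilyloxy)-2-methylpropanoic acid
Product: 21 (R)-3-(tert-butyldiphenylsilyloxy)-2-methylpropanoyl fluoride
Conditions: cyanuric fluoride, pyridine, CH2Cl2, −10 °C
Reagents that add atoms: cyanuric fluoride, Fc1nc(F)nc(F)n1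
Why: Deoxyfluorination of the acid with cyanuric fluoride gives a stable acyl fluoride without enolising the α-centre.

Step 12
Reactants: 17 8α-(pinacolboryl)-15-(tert-butyldiphenylsilyloxy)elema-1,3,11(13)-trien-12,6α-olide; 21 (R)-3-(tert-butyldiphenylsilyloxy)-2-methylpropanoyl fluoride
Product: 23 8α-[(R)-3-(tert-butyldiphenylsilyloxy)-2-methylpropanoyloxy]-15-(tert-butyldiphenylsilyloxy)elema-1,3,11(13)-trien-12,6α-olide, via boric ester 22 (not isolated)
Conditions: Me3NO (anhydrous), THF, 50 °C; then 21, DMAP (10 mol %), 0 °C → rt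
Reagents that add atoms: trimethylamine N-oxide, C[N+](C)(C)[O-]
Why: Proposed new method: one-pot stereoretentive deborylative acyloxylation, in which the N-oxide adds to boron and C8 migrates from B to O with retention (as in amine-oxide or peroxide oxidation of boronic esters) to give the O-boryl alkoxide 22, whose B–O oxygen is then acylated by the acyl fluoride while fluoride passes to boron (strong B–F bond, DMAP as acyl shuttle), so the C8–O ester bond forms with the C8 configuration fixed in step 4 and no free C8 alkoxide is ever exposed next to the α-methylene lactone; closest known reactions are N-oxide oxidation of organoboronates and fluoride-driven acylation of silyl ethers by acyl fluorides.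

Step 13
Reactants: 23 8α-[(R)-3-(tert-butyldiphenylsilyloxy)-2-methylpropanoyloxy]-15-(tert-butyldiphenylsilyloxy)elema-1,3,11(13)-trien-12,6α-olide
Product: 24 8α-[(R)-3-hydroxy-2-methylpropanoyloxy]-15-hydroxyelema-1,3,11(13)-trien-12,6α-olide (CNP0133858.1)
Conditions: HF·pyridine, THF, 0 °C → rt
Reagents that add atoms: none
Why: Fluoride-mediated cleavage of both silyl ethers under buffered acidic conditions spares the ester, the α-methylene lactone and all stereocentres.

**Compound list**

1 | 2-bromoprop-2-en-1-ol | C=C(Br)CO | starting material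
2 | (2-bromoallyloxy)(tert-butyl)diphenylsilane | C=C(Br)CO[Si](c1ccccc1)(c1ccccc1)C(C)(C)C | intermediate
3 | 3-methylcyclohex-2-en-1-one | CC1=CC(=O)CCC1 | starting material
4 | (R)-3-methyl-3-vinylcyclohexan-1-one | C=C[C@]1(C)CCCC(=O)C1 | intermediate
5 | (R)-5-methyl-5-vinylcyclohex-2-en-1-one | C=C[C@]1(C)CC=CC(=O)C1 | intermediate
6 | (3R,5S)-3-methyl-5-(4,4,5,5-tetramethyl-1,3,2-dioxaborolan-2-yl)-3-vinylcyclohexan-1-one (boron cis to vinyl) | C=C[C@]1(C)C[C@H](B2OC(C)(C)C(C)(C)O2)CC(=O)C1 | intermediate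
7 | lithium enolate of 6 (C6=C7) | C=C[C@]1(C)C[C@H](B2OC(C)(C)C(C)(C)O2)C=C(O[Li])C1 | intermediate
8 | ethyl 2-[4-methyl-2-oxo-6-(pinacolboryl)-4-vinylcyclohexyl]acetate (7β-CH2CO2Et, 8α-B, 10β-Me) | C=C[C@]1(C)C[C@H](B2OC(C)(C)C(C)(C)O2)[C@@H](CC(=O)OCC)C(=O)C1 | intermediate
9 | lithium enolate of 8 (C5=C6) | C=C[C@]1(C)C[C@H](B2OC(C)(C)C(C)(C)O2)[C@@H](CC(=O)OCC)C(O[Li])=C1 | intermediate
10 | lithium dienolate of 11 (C5=C6, conjugated with C4=C3) | C=C[C@]1(C)C[C@H](B2OC(C)(C)C(C)(C)O2)[C@@H](CC(=O)OCC)C(O[Li])=C1C(=C)CO[Si](c2ccccc2)(c2ccccc2)C(C)(C)C | intermediate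
11 | ethyl 2-[3-[3-(tert-butyldiphenylsilyloxy)prop-1-en-2-yl]-4-methyl-2-oxo-6-(pinacolboryl)-4-vinylcyclohexyl]acetate (5β-alkenyl, 7β, 8α-B, 10β-Me) | C=C[C@]1(C)C[C@H](B2OC(C)(C)C(C)(C)O2)[C@@H](CC(=O)OCC)C(=O)[C@H]1C(=C)CO[Si](c2ccccc2)(c2ccccc2)C(C)(C)C | intermediate
12 | 6α-hydroxy ester from 11 (5β, 6α-OH, 7β, 8α-B) | C=C[C@]1(C)C[C@H](B2OC(C)(C)C(C)(C)O2)[C@@H](CC(=O)OCC)[C@H](O)[C@H]1C(=C)CO[Si](c2ccccc2)(c2ccccc2)C(C)(C)C | intermediate
13 | 8α-(pinacolboryl)-15-(tert-butyldiphenylsilyloxy)elema-1,3-dien-12,6α-olide (trans-fused lactone) | C=C[C@]1(C)C[C@H](B3OC(C)(C)C(C)(C)O3)[C@H]2CC(=O)O[C@@H]2[C@H]1C(=C)CO[Si](c3ccccc3)(c3ccccc3)C(C)(C)C | intermediate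
14 | lithium enolate of lactone 13 | C=C[C@]1(C)C[C@H](B3OC(C)(C)C(C)(C)O3)[C@H]2C=C(O[Li])O[C@@H]2[C@H]1C(=C)CO[Si](c3ccccc3)(c3ccccc3)C(C)(C)C | intermediate
15 | 11-(dimethylaminomethyl) lactone (Mannich base, C11 epimers) | C=C[C@]1(C)C[C@H](B3OC(C)(C)C(C)(C)O3)[C@H]2C(CN(C)C)C(=O)O[C@@H]2[C@H]1C(=C)CO[Si](c3ccccc3)(c3ccccc3)C(C)(C)C | intermediate
16 | 11-(trimethylammoniomethyl) lactone iodide | C=C[C@]1(C)C[C@H](B3OC(C)(C)C(C)(C)O3)[C@H]2C(C[N+](C)(C)C)C(=O)O[C@@H]2[C@H]1C(=C)CO[Si](c3ccccc3)(c3ccccc3)C(C)(C)C.[I-] | intermediate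
17 | 8α-(pinacolboryl)-15-(tert-butyldiphenylsilyloxy)elema-1,3,11(13)-trien-12,6α-olide | C=C[C@]1(C)C[C@H](B3OC(C)(C)C(C)(C)O3)[C@H]2C(=C)C(=O)O[C@@H]2[C@H]1C(=C)CO[Si](c3ccccc3)(c3ccccc3)C(C)(C)C | intermediate
18 | methyl (R)-3-hydroxy-2-methylpropanoate (Roche ester) | COC(=O)[C@H](C)CO | starting material
19 | methyl (R)-3-(tert-butyldiphenylsilyloxy)-2-methylpropanoate | COC(=O)[C@H](C)CO[Si](c1ccccc1)(c1ccccc1)C(C)(C)C | intermediate
20 | (R)-3-(tert-butyldiphenylsilyloxy)-2-methylpropanoic acid | OC(=O)[C@H](C)CO[Si](c1ccccc1)(c1ccccc1)C(C)(C)C | intermediate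
21 | (R)-3-(tert-butyldiphenylsilyloxy)-2-methylpropanoyl fluoride | FC(=O)[C@H](C)CO[Si](c1ccccc1)(c1ccccc1)C(C)(C)C | intermediate
22 | 8α-(pinacolboryloxy)-15-(tert-butyldiphenylsilyloxy)elema-1,3,11(13)-trien-12,6α-olide | C=C[C@]1(C)C[C@H](OB3OC(C)(C)C(C)(C)O3)[C@H]2C(=C)C(=O)O[C@@H]2[C@H]1C(=C)CO[Si](c3ccccc3)(c3ccccc3)C(C)(C)C | intermediate
23 | 8α-[(R)-3-(tert-butyldiphenylsilyloxy)-2-methylpropanoyloxy]-15-(tert-butyldiphenylsilyloxy)elema-1,3,11(13)-trien-12,6α-olide | C=C[C@]1(C)C[C@H](OC(=O)[C@H](C)CO[Si](c3ccccc3)(c3ccccc3)C(C)(C)C)[C@H]2C(=C)C(=O)O[C@@H]2[C@H]1C(=C)CO[Si](c3ccccc3)(c3ccccc3)C(C)(C)C | intermediate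
24 | 8α-[(R)-3-hydroxy-2-methylpropanoyloxy]-15-hydroxyelema-1,3,11(13)-trien-12,6α-olide (CNP0133858.1) | C=C[C@]1(C)C[C@H](OC(=O)[C@H](C)CO)[C@H]2C(=C)C(=O)O[C@@H]2[C@H]1C(=C)CO | target

**Step count and risk**

Total step count: 13. Longest linear sequence: 9 steps (steps 2–8, 12 and 13, from 3-methylcyclohex-2-en-1-one).

Steps most likely to fail:

Step 12 (new deborylative acyloxylation). The N-oxide oxidation of a hindered secondary boronate may be slow, or the boric ester may not take the acyl group. The fallback uses known chemistry and sets out from 17: oxidise the C–B bond with sodium perborate (NaBO3·4H2O, THF/pH 7 buffer, 0 °C) to the 8α-alcohol F1, then esterify F1 with acid 20 under carbodiimide conditions (DIC, DMAP, CH2Cl2). This comes back to the route at 23.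

Step 6 (Pd α-alkenylation at the neopentylic C5 and kinetic protonation). Coupling at so hindered an enolate carbon may stall. The fallback sets out from 8 and reverses the polarity at C5: LDA/TMSCl gives the kinetic trimethylsilyl enol ether F2, and NBS converts it into the α-bromo ketone F3. Nickel-catalysed Negishi coupling of F3 (NiCl2·glyme, bipyridine ligand, THF/DMA) with the alkenylzinc bromide F4, made from 2 by zinc insertion, gives the C5-epimeric alkenyl ketone F5. Re-enolisation of F5 with LiHMDS comes back to the route at 10, which is protonated with AcOH at −78 °C as in step 6 to give 11.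

Step 7 (configuration at C6 in the reduction). If the samarium reduction gives too much axial alcohol, the fallback sets out from 11 and takes the kinetic alcohol on purpose: L-Selectride (THF, −78 °C) attacks from the equatorial side and the 6β-alkoxide closes to the cis-fused 6β-lactone F6. LiOH opens F6 to the 6β-hydroxy acid F7, and Mitsunobu lactonisation (PPh3, DIAD, THF, 0 °C) forms the C6–O bond with inversion. This comes back to the route at 13.

**Further compounds**

F1 | step 12 | 8α-hydroxy-15-(tert-butyldiphenylsilyloxy)elema-1,3,11(13)-trien-12,6α-olide | C=C[C@]1(C)C[C@H](O)[C@H]2C(=C)C(=O)O[C@@H]2[C@H]1C(=C)CO[Si](c3ccccc3)(c3ccccc3)C(C)(C)C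
F2 | step 6 | trimethylsilyl enol ether of 8 (C5=C6) | C=C[C@]1(C)C[C@H](B2OC(C)(C)C(C)(C)O2)[C@@H](CC(=O)OCC)C(O[Si](C)(C)C)=C1
F3 | step 6 | 5-bromo derivative of 8 (C5 epimers) | C=C[C@]1(C)C[C@H](B2OC(C)(C)C(C)(C)O2)[C@@H](CC(=O)OCC)C(=O)C1Br
F4 | step 6 | [3-(tert-butyldiphenylsilyloxy)prop-1-en-2-yl]zinc bromide | C=C([Zn]Br)CO[Si](c1ccccc1)(c1ccccc1)C(C)(C)C
F5 | step 6 | C5-epimeric mixture of 11 | C=C[C@]1(C)C[C@H](B2OC(C)(C)C(C)(C)O2)[C@@H](CC(=O)OCC)C(=O)C1C(=C)CO[Si](c2ccccc2)(c2ccccc2)C(C)(C)C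
F6 | step 7 | 8α-(pinacolboryl)-15-(tert-butyldiphenylsilyloxy)elema-1,3-dien-12,6β-olide (cis-fused) | C=C[C@]1(C)C[C@H](B3OC(C)(C)C(C)(C)O3)[C@H]2CC(=O)O[C@H]2[C@H]1C(=C)CO[Si](c3ccccc3)(c3ccccc3)C(C)(C)C
F7 | step 7 | 6β-hydroxy acid from F6 | C=C[C@]1(C)C[C@H](B2OC(C)(C)C(C)(C)O2)[C@@H](CC(=O)O)[C@@H](O)[C@H]1C(=C)CO[Si](c2ccccc2)(c2ccccc2)C(C)(C)C
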